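Molar per minute is the unit I reckon in: I follow the rate of E in the noon run, where it starts, what slows it and by what factor.

| setting | summer | dusk | midnight | noon |
|---|---|---|---|---|
| X | 0.600 M | 0.600 M | 0.900 M | 0.600 M |
| Z | 1.80 M | 1.80 M | 1.80 M | 0.360 M |
| L | 0.0180 M | 0.0270 M | 0.0180 M | 0.0180 M |
| time |  |  |  | 17 min |

| summer run: time / min | summer run: [E] / M | dusk run: time / min | dusk run: [E] / M | midnight run: time / min | midnight run: [E] / M |
|---|---|---|---|---|---|
| 2.4 | 0.1491 | 2.4 | 0.2070 | 2.4 | 0.1917 |
| 4.9 | 0.2609 | 4.9 | 0.3408 | 4.9 | 0.3268 |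
| 7.3 | 0.3356 | 7.3 | 0.4148 | 7.3 | 0.4235 |
| 9.7 | 0.3892 | 9.7 | 0.4659 | 9.7 | 0.4991 |
| 12 | 0.4330 | 12 | 0.5038 | 12 | 0.5493 |
| 15 | 0.4747 | 15 | 0.5340 | 15 | 0.6131 |
| 17 | 0.4920 | 17 | 0.5461 | 17 | 0.6432 |

(each reading ± 0.002 M)

- how the opening rate goes with [L] round the charge of the summer run: the exponent of the rate at two percent of X gone to E
- how the opening rate goes with [X] round the charge of the summer run: the exponent of the rate at two percent of X gone to E (one fixed amount of E, the same in the runs compared)
- E in the noon run at 17 min, as a share of the X charged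

- Overall: X + Z -> E, with L as catalyst.
- Constant volume, constant temperature.
- A reading of a species includes what of it is bound.
- "The second partner" is Z.
- An order is taken over about fifteen percent of the charge, up and down.

Dusk at 4.9 min reads 0.3408 M and summer at 7.3 min reads 0.3356 M, at nearly equal L·t, so I take E to follow L·t, an order of 1 in L. Extrapolating the first two mean rates to zero time gives an opening rate r_open of 0.0706 M min⁻¹ in summer and 0.0925 M min⁻¹ in midnight, so the order in X reads n = 0.665, with the scatter of two extrapolations in it.

I carry the leftover factor s, the share of the opening rate still present at mid-run once the losses of Z and X are divided out. I assume first order in Z; summer, dusk and midnight were all charged with 1.80 M of it. In summer, from 7.3 min to 9.7 min, E averages 0.362 M, and with f_Z and f_X the remaining shares of Z and of X to the power n: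

s = r / (r_open · f_Z · f_X) = 0.0223 M min⁻¹ / (0.0706 M min⁻¹ · 0.799 · 0.540) = 0.733

Midnight in the same window holds more E, 0.461 M, yet reads s = 0.738, so at this charge of L I tie s to the clock, not to E.

Noon has the L and X of summer, and Z, at 0.360 M, is the limiting reagent. On my assumption for Z, its opening rate is 0.0141 M min⁻¹, worth 0.240 M over 17 min if nothing slowed it. The window is centred on mid-run, so s applies; I take the depletion at half the final E and repeat:

E = 0.176 M → 0.120 M → 0.137 M → 0.132 M → 0.133 M

With mid-run values standing for the means over the noon run, s = 0.733, f_Z = 0.815 and f_X = 0.925, so I commit to 22.2 % of the X charged.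

The forecast gives 1 (0.9 to 1.1) for L, 0.55 (0.42 to 0.7) for X and 27 % (15 % to 42 %) for noon, above my figure, with “first order in Z, which is unproven”.

The flask gives 1.0 for L, 0.58 for X and 21.9 % for noon.

    L + X + Z → E + L (18.06 L² mol⁻² min⁻¹)
    2 L → 2 Gu (1.764 L mol⁻¹ min⁻¹)
    2 X ⇌ X2, settled at all times (13.80 L mol⁻¹)

In the noon run that is 0.131 M of E, a mean rate of 0.00773 M min⁻¹, or 0.548 of my opening rate; dividing by s leaves 0.748. The step to Gu alone gives L at this charge a first half-life of 15.7 min. In the dusk run, from 7.3 min to 9.7 min, L·t is 1.50 times that of the summer window, and with E at 0.440 M and an opening rate reckoned from summer's at 0.106 M min⁻¹, s reads 0.642.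

(All runs were generated by integration with made-up constants, noise included.)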